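**Retrosynthetic overview**
1. Kwakhurin ⇐ its 2′-O-TIPS ether (fluoride).
2. Key disconnection C3–C1′, with ring C closed in the same flask: the enaminone of 2,4-dihydroxyacetophenone (C3 is the nucleophilic enamine carbon) plus ring B as a masked o-benzoquinone (6,6-dimethoxycyclohexa-2,4-dienone). The ketal makes the phenol carbon para to OH an electrophile (a phenoxenium, i.e. vinylogous enolonium, equivalent), so two normally nucleophilic carbons are joined.
3. Masked o-benzoquinone ⇐ PhI(OAc)2/MeOH on a guaiacol-type phenol with free 4′-OH, 5′-OMe, 6′-prenyl and 2′-OTIPS.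
4. That phenol ⇐ 4-methoxy-5-prenylresorcinol ⇐ 4-methoxyresorcinol, the prenyl group being placed by OMe-directed ortho-lithiation of the bis-TIPS ether.
5. Ring order: rings A and B are bought as benzenoid starting materials; ring C (the pyranone) is the only ring made, and it is made last, in the coupling step.

Assumption: the target has no stereocentre and no stereogenic double bond, so the SMILES defines it completely and nothing stereochemical has to be set.

**Route**

Step 1
Reactants: 1 4-methoxybenzene-1,3-diol (4-methoxyresorcinol)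
Product: 2 1-methoxy-2,4-bis[(triisopropylsilyl)oxy]benzene
Conditions: TIPSCl (2.4 equiv), imidazole (5 equiv), DMF, 40 °C
Reagents that add atoms: chlorotriisopropylsilane, CC(C)[Si](Cl)(C(C)C)C(C)C
Why: Exhaustive silyl ether formation turns both phenols into bulky, non-coordinating OTIPS groups that neither direct lithiation nor allow it next to themselves, so OMe becomes the only directing group.

Step 2
Reactants: 2 1-methoxy-2,4-bis[(triisopropylsilyl)oxy]benzene; 3 1-bromo-3-methylbut-2-ene (prenyl bromide)
Product: 6 4-methoxy-5-(3-methylbut-2-en-1-yl)benzene-1,3-diol, via aryllithium 4 (not isolated), via bis-TIPS prenylarene 5 (not isolated)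
Conditions: n-BuLi (1.4 equiv), TMEDA, Et2O, 0 °C→rt; CuBr·SMe2 (20 mol %), 3 (1.5 equiv), −78 °C→rt; then TBAF (3 equiv), AcOH (3 equiv), THF, rt
Reagents that add atoms: none
Why: Directed ortho-metalation puts lithium on the single free position ortho to OMe (future C6′; the other two C–H bonds are screened by OTIPS), copper-catalysed allylic substitution at the primary carbon of 3 gives the linear prenyl arene, and fluoride desilylation in the same flask frees both phenols.

Step 3
Reactants: 6 4-methoxy-5-(3-methylbut-2-en-1-yl)benzene-1,3-diol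
Product: 7 2-methoxy-3-(3-methylbut-2-en-1-yl)-5-[(triisopropylsilyl)oxy]phenol
Conditions: TIPSCl (1.0 equiv), imidazole (2 equiv), CH2Cl2, −20→0 °C
Reagents that add atoms: chlorotriisopropylsilane, CC(C)[Si](Cl)(C(C)C)C(C)C
Why: Sterically controlled monosilylation: the OH para to OMe has two ortho hydrogens, whereas the other OH is hydrogen-bonded to and crowded by the out-of-plane OMe, so one equivalent of the bulky chloride caps only the future 2′-oxygen, the one phenol that could later close a benzofuran.

Step 4
Reactants: 8 1-(2,4-dihydroxyphenyl)ethan-1-one (2,4-dihydroxyacetophenone); 9 1,1-dimethoxy-N,N-dimethylmethanamine (DMF dimethyl acetal)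
Product: 10 (E)-1-(2,4-dihydroxyphenyl)-3-(dimethylamino)prop-2-en-1-one
Conditions: 9 (1.3 equiv), toluene, 80 °C
Reagents that add atoms: none
Why: Enaminone formation by condensation of the methyl ketone with the amide acetal installs the future C2 and makes the future C3 a strongly nucleophilic enamine carbon; a small excess of 9 at moderate temperature limits O-methylation of the phenols.

Step 5
Reactants: 7 2-methoxy-3-(3-methylbut-2-en-1-yl)-5-[(triisopropylsilyl)oxy]phenol; 10 (E)-1-(2,4-dihydroxyphenyl)-3-(dimethylamino)prop-2-en-1-one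
Product: 13 7-hydroxy-3-{4-hydroxy-3-methoxy-2-(3-methylbut-2-en-1-yl)-6-[(triisopropylsilyl)oxy]phenyl}-4H-chromen-4-one, via masked o-benzoquinone 11 (not isolated), via α-aryl enaminone 12 (not isolated)
Conditions: PhI(OAc)2 (1.0 equiv), MeOH, −10 °C, 10 min; then 10 (1.3 equiv), HFIP (HFIP/MeOH ≥ 10:1), 0 °C→rt
Reagents that add atoms: methanol, CO (second ketal methoxy of 11; one of the two ketal methoxy groups remains as 5′-OMe)
Why: Proposed new method: PhI(OAc)2/MeOH dearomatises the guaiacol unit of 7 to the ketal 11 (oxidative ketalisation of a 2-methoxyphenol), which in HFIP with the AcOH formed acts as a para-hydroxyaryl cation (phenoxenium, vinylogous enolonium) equivalent; the enamine carbon of 10 attacks C4 of the dienone (future C1′) in an SN2′ sense with loss of MeOH, attack on the C3′ side being disfavoured because that carbon is the electron-rich α-carbon of the vinylogous silyl ester and both Michael positions being substituted; the ring re-aromatises to 12 and the 2-OH of ring A adds to the iminium carbon and expels Me2NH to close ring C, while the silylated 2′-oxygen cannot close a benzofuran; the closest known reaction types are the acid- or fluoroalcohol-promoted SN2′ coupling of quinone monoacetals with carbon nucleophiles and the electrophile-triggered chromone annulation of o-hydroxyaryl enaminones.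

Step 6
Reactants: 13 7-hydroxy-3-{4-hydroxy-3-methoxy-2-(3-methylbut-2-en-1-yl)-6-[(triisopropylsilyl)oxy]phenyl}-4H-chromen-4-one
Product: 14 kwakhurin, 3-[4,6-dihydroxy-3-methoxy-2-(3-methylbut-2-en-1-yl)phenyl]-7-hydroxy-4H-chromen-4-one
Conditions: TBAF (1.2 equiv), AcOH (1.2 equiv), THF, 0 °C
Reagents that add atoms: none
Why: Fluoride desilylation of the aryl silyl ether, buffered with AcOH so that the base-sensitive pyranone and the prenyl group are untouched; the target has no stereocentre to set.

**Compound list**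
1 | 4-methoxybenzene-1,3-diol | COc1ccc(O)cc1O | starting material
2 | 1-methoxy-2,4-bis[(triisopropylsilyl)oxy]benzene | COc1ccc(O[Si](C(C)C)(C(C)C)C(C)C)cc1O[Si](C(C)C)(C(C)C)C(C)C | intermediate
3 | 1-bromo-3-methylbut-2-ene | CC(C)=CCBr | starting material
4 | {2-methoxy-3,5-bis[(triisopropylsilyl)oxy]phenyl}lithium | COc1c([Li])cc(O[Si](C(C)C)(C(C)C)C(C)C)cc1O[Si](C(C)C)(C(C)C)C(C)C | intermediate (not isolated)
5 | 2-methoxy-1-(3-methylbut-2-en-1-yl)-3,5-bis[(triisopropylsilyl)oxy]benzene | COc1c(CC=C(C)C)cc(O[Si](C(C)C)(C(C)C)C(C)C)cc1O[Si](C(C)C)(C(C)C)C(C)C | intermediate (not isolated)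
6 | 4-methoxy-5-(3-methylbut-2-en-1-yl)benzene-1,3-diol | COc1c(CC=C(C)C)cc(O)cc1O | intermediate
7 | 2-methoxy-3-(3-methylbut-2-en-1-yl)-5-[(triisopropylsilyl)oxy]phenol | COc1c(CC=C(C)C)cc(O[Si](C(C)C)(C(C)C)C(C)C)cc1O | intermediate
8 | 1-(2,4-dihydroxyphenyl)ethan-1-one | CC(=O)c1ccc(O)cc1O | starting material
9 | 1,1-dimethoxy-N,N-dimethylmethanamine | COC(OC)N(C)C | starting material
10 | (E)-1-(2,4-dihydroxyphenyl)-3-(dimethylamino)prop-2-en-1-one | CN(C)/C=C/C(=O)c1ccc(O)cc1O | intermediate
11 | 6,6-dimethoxy-5-(3-methylbut-2-en-1-yl)-3-[(triisopropylsilyl)oxy]cyclohexa-2,4-dien-1-one | COC1(OC)C(CC=C(C)C)=CC(O[Si](C(C)C)(C(C)C)C(C)C)=CC1=O | intermediate (not isolated)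
12 | (E)-1-(2,4-dihydroxyphenyl)-3-(dimethylamino)-2-{4-hydroxy-3-methoxy-2-(3-methylbut-2-en-1-yl)-6-[(triisopropylsilyl)oxy]phenyl}prop-2-en-1-one | CN(C)/C=C(/C(=O)c1ccc(O)cc1O)c1c(CC=C(C)C)c(OC)c(O)cc1O[Si](C(C)C)(C(C)C)C(C)C | intermediate (not isolated)
13 | 7-hydroxy-3-{4-hydroxy-3-methoxy-2-(3-methylbut-2-en-1-yl)-6-[(triisopropylsilyl)oxy]phenyl}-4H-chromen-4-one | COc1c(O)cc(O[Si](C(C)C)(C(C)C)C(C)C)c(-c2coc3cc(O)ccc3c2=O)c1CC=C(C)C | intermediate
14 | kwakhurin, 3-[4,6-dihydroxy-3-methoxy-2-(3-methylbut-2-en-1-yl)phenyl]-7-hydroxy-4H-chromen-4-one | COc1c(O)cc(O)c(-c2coc3cc(O)ccc3c2=O)c1CC=C(C)C | target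

**Totals**
Total step count: 6. Longest linear sequence: 5 steps (steps 1, 2, 3, 5, 6; step 4 is the one-step side branch).

**Three steps most likely to fail, each with a fallback**

Step 5 (key coupling). The ketal 11 may react at the wrong ring position, cycloadd with the enaminone, or not react before 10 cyclises by itself. The fallback makes the C3–C1′ bond by cross-coupling; it sets out from 10 and 7 and comes back at 13. Iodine in MeOH converts 10 into 7-hydroxy-3-iodo-4H-chromen-4-one F1 (C3 iodination, ring closure, loss of Me2NH). NIS in MeCN at −20 °C iodinates 7 para to its free OH to give 4-iodo-2-methoxy-3-(3-methylbut-2-en-1-yl)-5-[(triisopropylsilyl)oxy]phenol F2. Pd(dppf)Cl2, B2pin2 and KOAc in dioxane turn F2 into 2-methoxy-3-(3-methylbut-2-en-1-yl)-4-(4,4,5,5-tetramethyl-1,3,2-dioxaborolan-2-yl)-5-[(triisopropylsilyl)oxy]phenol F3. Suzuki–Miyaura coupling of F1 with F3 (Pd(OAc)2, SPhos, K3PO4, dioxane/H2O) gives 13, which goes on to step 6.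

Step 2 (lithiation/prenylation). The OMe group is a weak director and is crowded by the neighbouring OTIPS, so lithiation may be slow or unselective, and the allylation may give some branched product. The fallback replaces metalation by C–H borylation; it sets out from 2 and comes back at 5. [Ir(OMe)(cod)]2, dtbpy and B2pin2 borylate the least hindered C–H bond (ortho to OMe; the other two are ortho to OTIPS) to give 2-{2-methoxy-3,5-bis[(triisopropylsilyl)oxy]phenyl}-4,4,5,5-tetramethyl-1,3,2-dioxaborolane F4. Pd(PPh3)4 and K3PO4 then couple F4 with 3 at its primary carbon to give 5, which is desilylated as in the second half of step 2.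

Step 3 (selective monosilylation). Selectivity between the two phenols of 6 may be only moderate. The fallback differentiates the two oxygens after dearomatisation instead; it sets out from 6 and comes back at 11. PhI(OAc)2 in MeOH oxidises the unprotected diol (either OH leads to the same product) to 3-hydroxy-4,4-dimethoxy-5-(3-methylbut-2-en-1-yl)cyclohexa-2,5-dien-1-one F5. TIPSOTf with 2,6-lutidine silylates the oxygen of this vinylogous acid that is remote from the quaternary ketal carbon, giving 11, which is treated with 10 in HFIP as in step 5.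

**Further compounds**
F1 | step 5 | 7-hydroxy-3-iodo-4H-chromen-4-one | O=c1c(I)coc2cc(O)ccc12
F2 | step 5 | 4-iodo-2-methoxy-3-(3-methylbut-2-en-1-yl)-5-[(triisopropylsilyl)oxy]phenol | COc1c(CC=C(C)C)c(I)c(O[Si](C(C)C)(C(C)C)C(C)C)cc1O
F3 | step 5 | 2-methoxy-3-(3-methylbut-2-en-1-yl)-4-(4,4,5,5-tetramethyl-1,3,2-dioxaborolan-2-yl)-5-[(triisopropylsilyl)oxy]phenol | COc1c(CC=C(C)C)c(B2OC(C)(C)C(C)(C)O2)c(O[Si](C(C)C)(C(C)C)C(C)C)cc1O
F4 | step 2 | 2-{2-methoxy-3,5-bis[(triisopropylsilyl)oxy]phenyl}-4,4,5,5-tetramethyl-1,3,2-dioxaborolane | COc1c(B2OC(C)(C)C(C)(C)O2)cc(O[Si](C(C)C)(C(C)C)C(C)C)cc1O[Si](C(C)C)(C(C)C)C(C)C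
F5 | step 3 | 3-hydroxy-4,4-dimethoxy-5-(3-methylbut-2-en-1-yl)cyclohexa-2,5-dien-1-one | COC1(OC)C(O)=CC(=O)C=C1CC=C(C)C
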